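**Plan**

Target: (3R)-5,7,4'-trihydroxy-6,3'-diprenylisoflavanone (prenyl = 3-methylbut-2-en-1-yl; isoflavonoid numbering throughout).
Cuts: first the C3–H bond (back to the achiral isoflavone), then ring A at C4a–C5, C5–C6 and C7–C8 (C8–C8a is re-made in the same operation by a 1,2-shift). Next comes C3–C1' between rings C and B, and last the C3'–prenyl bond and the ynol ether.
Enabling feature: ring A carries in unbroken order C5–OH, C6–prenyl, C7–O and C8–H and shares C4a–C8a with the pyranone ring C. A ketene carbon (C5), the two carbons of a prenylated siloxyalkyne (C6, C7), a former diazo carbon (C8) and the C2=C3 bond of a 4-pyranone (C8a, C4a) map onto it atom for atom.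
Forward order: ring C is bought as kojic acid, ring B (C-prenylated 4-bromophenol) is joined to it by Suzuki coupling, the hydroxymethyl arm becomes a diazoacetyl group, and ring A is closed last.
Stereochemistry: the single centre C3 (R; CIP order C4 > C2 > C1' > H) comes from catalyst-controlled decarboxylative protonation of the C3=C4 enolate (palladium/PHOX) and is kept by an acidic fluoride deprotection.

Key step: step 9

Assumption: the sense of induction of the decarboxylative protonation depends on ligand, proton donor and enolate and cannot be derived with certainty for this substrate. The (S)-ligand is written, C3 is to be checked on the first batch (CD, chiral HPLC), and the (R)-ligand is used under otherwise identical conditions should the 3S series result.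
Abbreviations: TBS = tert-butyldimethylsilyl, TIPS = triisopropylsilyl, pin = pinacolato.

**Step 1**
Reactants: 1 4-bromophenol; 2 prenyl bromide
Product: 3 4-bromo-2-prenylphenol
Conditions: NaH, PhMe, 0 °C; then 2, rt
Reagents that add atoms: none
Why: ortho-C-alkylation of a phenol salt, in which the non-polar solvent keeps the sodium salt tightly aggregated at oxygen, so the allylic bromide is attacked in SN2 fashion by the ortho carbon (para is blocked by bromine) and the dienone re-aromatizes.

**Step 2**
Reactants: 3 4-bromo-2-prenylphenol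
Product: 4 (4-bromo-2-prenylphenoxy)(tert-butyl)dimethylsilane
Conditions: TBSCl, imidazole, DMF, rt
Reagents that add atoms: tert-butyldimethylsilyl chloride, CC(C)(C)[Si](C)(C)Cl
Why: imidazole-promoted silylation of a phenol, giving an aryl silyl ether that should withstand cross-coupling, oxidation, light and hydride and leave with fluoride at the end.

**Step 3**
Reactants: 4 (4-bromo-2-prenylphenoxy)(tert-butyl)dimethylsilane
Product: 5 tert-butyldimethyl[2-prenyl-4-(4,4,5,5-tetramethyl-1,3,2-dioxaborolan-2-yl)phenoxy]silane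
Conditions: B2pin2, PdCl2(dppf) (3 mol %), KOAc, 1,4-dioxane, 85 °C
Reagents that add atoms: bis(pinacolato)diboron, CC1(C)OB(OC1(C)C)B1OC(C)(C)C(C)(C)O1
Why: Miyaura borylation of an aryl bromide, in which the weak acetate base neither starts homocoupling nor cleaves the aryl silyl ether and the trisubstituted alkene is inert.

**Step 4**
Reactants: 6 kojic acid
Product: 7 6-(hydroxymethyl)-4-oxo-4H-pyran-3-yl trifluoromethanesulfonate (kojic acid 5-O-triflate)
Conditions: PhNTf2, Et3N, MeCN, 0 °C → rt
Reagents that add atoms: N-phenylbis(trifluoromethanesulfonimide), O=S(=O)(N(c1ccccc1)S(=O)(=O)C(F)(F)F)C(F)(F)F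
Why: chemoselective O-sulfonylation, since only the acidic enolic 5-OH is deprotonated by the amine and the mild triflyl donor does not react with the neutral primary alcohol.

**Step 5**
Reactants: 7 kojic acid 5-O-triflate; 5 ring B pinacol boronate
Product: 8 5-[4-(tert-butyldimethylsilyloxy)-3-prenylphenyl]-2-(hydroxymethyl)-4H-pyran-4-one
Conditions: PdCl2(dppf) (5 mol %), K3PO4, THF–H2O (10:1), 50 °C
Reagents that add atoms: none
Why: Suzuki–Miyaura coupling, in which the electron-poor pyranonyl triflate adds readily to zerovalent palladium, so a mild phosphate base and a low temperature suffice and both the base-sensitive pyranone and the aryl silyl ether are spared.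

**Step 6**
Reactants: 8 5-aryl-2-(hydroxymethyl)-4H-pyran-4-one
Product: 10 5-[4-(tert-butyldimethylsilyloxy)-3-prenylphenyl]-4-oxo-4H-pyran-2-carboxylic acid, via pyranone-2-carbaldehyde 9 (not isolated)
Conditions: TEMPO (20 mol %), PhI(OAc)2 (2.2 equiv), MeCN–H2O (1:1), rt
Reagents that add atoms: water, O
Why: oxoammonium (TEMPO/diacetoxyiodobenzene) oxidation of a primary alcohol through aldehyde 9, whose hydrate forms easily next to the electron-poor ring and is oxidized on to the acid, in a chlorine-free and nearly neutral medium that leaves the prenyl alkene and the silyl ether alone.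

**Step 7**
Reactants: 10 5-aryl-4-oxo-4H-pyran-2-carboxylic acid
Product: 12 2-(diazoacetyl)-5-[4-(tert-butyldimethylsilyloxy)-3-prenylphenyl]-4H-pyran-4-one, via pyranone-2-carbonyl chloride 11 (not isolated)
Conditions: Me2C=C(Cl)NMe2, CH2Cl2, 0 °C; then CH2N2 (1.5 equiv), Et3N, Et2O–CH2Cl2, −20 → 0 °C
Reagents that add atoms: diazomethane, C=[N+]=[N-]; 1-chloro-N,N,2-trimethylprop-1-en-1-amine, CC(C)=C(Cl)N(C)C (chlorine of 11 only)
Why: Arndt–Eistert-type acylation of diazomethane in the Newman–Beal variant, where the α-chloroenamine makes the acid chloride without free HCl (which would add to the prenyl group) and Et3N takes up the HCl of the acylation, so little excess diazomethane is present and fast acylation at low temperature should outrun dipolar cycloaddition to the ring, as it does for chromone-2-carbonyl chlorides.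

**Step 8**
Reactants: 13 ethyl 4-methylpent-3-enoate
Product: 16 triisopropyl[(5-methylhex-4-en-1-yn-1-yl)oxy]silane, via lithium dibromoenolate 14 (not isolated), via lithium ynolate 15 (not isolated)
Conditions: CH2Br2, lithium 2,2,6,6-tetramethylpiperidide, THF, −78 °C; 13; LiN(SiMe3)2; n-BuLi, −78 °C → rt; TIPSOTf, −78 → 0 °C
Reagents that add atoms: dibromomethane, BrCBr; triisopropylsilyl trifluoromethanesulfonate, CC(C)[Si](OS(=O)(=O)C(F)(F)F)(C(C)C)C(C)C; LiN(SiMe3)2, [Li]N([Si](C)(C)C)[Si](C)(C)C, and n-BuLi, [Li]CCCC (lithium of 14 and 15 only)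
Why: Kowalski ynolate synthesis, in which LiCHBr2 adds to the ester, deprotonation gives 14, bromine–lithium exchange triggers a 1,2-shift of the prenyl group with loss of LiBr to ynolate 15, and the bulky silyl electrophile is taken up at oxygen rather than at carbon.

**Step 9**
Reactants: 12 2-(diazoacetyl)-5-aryl-4H-pyran-4-one; 16 prenylated triisopropylsiloxyalkyne
Product: 21 5-hydroxy-7-(triisopropylsilyloxy)-4'-(tert-butyldimethylsilyloxy)-6,3'-diprenylisoflavone, via pyranonylketene 17 (not isolated), via vinylcyclobutenone 18 (not isolated), via dienylketene 19 (not isolated), via cyclohexadienone 20 (not isolated)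
Conditions: 16 (1.5 equiv), hν (405 nm LED), PhMe (degassed), 20 °C; then 110 °C
Reagents that add atoms: none
Why: Proposed new method: excitation of the diazoketone n–π* band expels N2 and triggers a Wolff rearrangement in which pyranone C2 (future C8a) shifts from the acyl carbon to the former diazo carbon (C8), giving ketene 17, whose electrophilic carbonyl carbon (C5) is attacked by the oxygen-remote, prenyl-bearing carbon of ynol ether 16, so that a regiospecific [2+2] cycloaddition forms C5–C6 and C7–C8 in cyclobutenone 18. On heating, 18 opens by reversible 4π electrocyclic cleavage of its C5–C8 bond to dienylketene 19, ring A closes by thermal disrotatory 6π electrocyclization of the ketene carbon onto pyranone C3 (C4a–C5), and the 1,3-diketone tautomer 20 enolizes irreversibly to the hydrogen-bonded phenol 21. The closest known reaction type is the Danheiser benzannulation of vinyl, aryl and heteroaryl diazomethyl ketones with triisopropylsiloxyalkynes; new is the terminal 2π unit, the C2=C3 bond of a 4-pyranone, a cross-conjugated vinylogous ester that gives up far less aromatic stabilization than the benzene, furan or thiophene rings that already take part. No stereocentre has to be controlled, since C4 of 18 and C4a of 20 are transient and 21 is achiral. The step needs regioselectivity in the cycloaddition, secured by the polarity of the siloxyalkyne, site selectivity in the closure, secured because C3 is the only ring carbon next to pyranone C2 (the other neighbour is O1), and chemoselectivity for the ynol ether over the prenyl alkenes, secured by its much higher nucleophilicity towards ketenes. Light of 405 nm is chosen because neither the aryl-pyranone chromophore, which photoisomerizes under UV light, nor 21 should absorb there, and the excess of 16 together with the chelated, flanked position of O5–H should suppress ketene dimerization and O-acylation of the product.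

**Step 10**
Reactants: 21 5-hydroxy-7-(triisopropylsilyloxy)-4'-(tert-butyldimethylsilyloxy)-6,3'-diprenylisoflavone
Product: 22 5-(allyloxycarbonyloxy)-7-(triisopropylsilyloxy)-4'-(tert-butyldimethylsilyloxy)-6,3'-diprenylisoflavone
Conditions: ClCO2CH2CH=CH2, Et3N, DMAP (cat.), CH2Cl2, 0 °C → rt
Reagents that add atoms: allyl chloroformate, C=CCOC(=O)Cl
Why: DMAP-catalysed O-acylation of the chelated phenol; a carbonate and not a silyl ether is put on O5 because in the enolate of step 11 a group on O5 can shift to the neighbouring O4, which is harmless only when both oxygens end up with the same allyl carbonate, and because this group leaves in step 12 without a step of its own.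

**Step 11**
Reactants: 22 5-O-allyloxycarbonyl isoflavone
Product: 24 allyl 5-(allyloxycarbonyloxy)-3-[4-(tert-butyldimethylsilyloxy)-3-prenylphenyl]-6-prenyl-7-(triisopropylsilyloxy)-2H-chromen-4-yl carbonate, via lithium chromen-4-olate 23 (not isolated)
Conditions: LiBH(s-Bu)3 (1.3 equiv), THF, −78 °C; then ClCO2CH2CH=CH2 (3 equiv), −78 → 0 °C
Reagents that add atoms: allyl chloroformate, C=CCOC(=O)Cl; LiBH(s-Bu)3, [Li+].CCC(C)[BH-](C(C)CC)C(C)CC (lithium of 23 only, otherwise hydride)
Why: conjugate reduction of the isoflavone enone by a bulky trialkylborohydride (hydride to C2, which becomes CH2) gives the hindered tetrasubstituted enolate 23, which the hard chloroformate acylates at oxygen, and any carbonate lost from or shifted away from O5 is restored by the excess chloroformate.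

**Step 12**
Reactants: 24 bis(allyl carbonate)
Product: 25 (3R)-5-hydroxy-7-(triisopropylsilyloxy)-4'-(tert-butyldimethylsilyloxy)-6,3'-diprenylisoflavanone
Conditions: Pd2(dba)3 (5 mol %), (S)-(CF3)3-t-BuPHOX (12.5 mol %), Meldrum's acid (5 equiv), 1,4-dioxane, 25 °C
Reagents that add atoms: none
Why: palladium-catalysed decarboxylative asymmetric protonation, a reaction type established for isoflavanones, in which zerovalent palladium ionizes the enol carbonate, CO2 is lost and the enolate is protonated at C3 by Meldrum's acid within the chiral environment of the PHOX-bound allylpalladium cation, which selects the enolate face and so sets C3 (R), while the aryl allyl carbonate on O5 falls to the same catalyst (Tsuji–Trost deallylation) and the Meldrum's acid anion takes up both allyl groups.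

**Step 13**
Reactants: 25 (3R)-bis-silyl isoflavanone
Product: 26 (3R)-5,7,4'-trihydroxy-6,3'-diprenylisoflavanone (target)
Conditions: Et3N·3HF, THF, 0 °C → rt
Reagents that add atoms: none
Why: fluoride cleavage of the two aryl silyl ethers in a slightly acidic medium, where neither base-induced enolization of the α-aryl ketone (C3 stays R) nor acid-induced chroman formation from the ortho-prenylphenols should take place.

**Compound list**

1 | 4-bromophenol | Oc1ccc(Br)cc1 | starting material
2 | prenyl bromide (1-bromo-3-methylbut-2-ene) | CC(C)=CCBr | starting material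
3 | 4-bromo-2-prenylphenol | CC(C)=CCc1cc(Br)ccc1O | intermediate
4 | (4-bromo-2-prenylphenoxy)(tert-butyl)dimethylsilane | CC(C)=CCc1cc(Br)ccc1O[Si](C)(C)C(C)(C)C | intermediate
5 | tert-butyldimethyl[2-prenyl-4-(4,4,5,5-tetramethyl-1,3,2-dioxaborolan-2-yl)phenoxy]silane | CC(C)=CCc1cc(B2OC(C)(C)C(C)(C)O2)ccc1O[Si](C)(C)C(C)(C)C | intermediate
6 | kojic acid (5-hydroxy-2-(hydroxymethyl)-4H-pyran-4-one) | OCc1cc(=O)c(O)co1 | starting material
7 | 6-(hydroxymethyl)-4-oxo-4H-pyran-3-yl trifluoromethanesulfonate | OCc1cc(=O)c(OS(=O)(=O)C(F)(F)F)co1 | intermediate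
8 | 5-[4-(tert-butyldimethylsilyloxy)-3-prenylphenyl]-2-(hydroxymethyl)-4H-pyran-4-one | OCc1cc(=O)c(-c2ccc(O[Si](C)(C)C(C)(C)C)c(CC=C(C)C)c2)co1 | intermediate
9 | 5-[4-(tert-butyldimethylsilyloxy)-3-prenylphenyl]-4-oxo-4H-pyran-2-carbaldehyde (not isolated) | O=Cc1cc(=O)c(-c2ccc(O[Si](C)(C)C(C)(C)C)c(CC=C(C)C)c2)co1 | intermediate
10 | 5-[4-(tert-butyldimethylsilyloxy)-3-prenylphenyl]-4-oxo-4H-pyran-2-carboxylic acid | OC(=O)c1cc(=O)c(-c2ccc(O[Si](C)(C)C(C)(C)C)c(CC=C(C)C)c2)co1 | intermediate
11 | 5-[4-(tert-butyldimethylsilyloxy)-3-prenylphenyl]-4-oxo-4H-pyran-2-carbonyl chloride (not isolated) | ClC(=O)c1cc(=O)c(-c2ccc(O[Si](C)(C)C(C)(C)C)c(CC=C(C)C)c2)co1 | intermediate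
12 | 2-(diazoacetyl)-5-[4-(tert-butyldimethylsilyloxy)-3-prenylphenyl]-4H-pyran-4-one | [N-]=[N+]=CC(=O)c1cc(=O)c(-c2ccc(O[Si](C)(C)C(C)(C)C)c(CC=C(C)C)c2)co1 | intermediate
13 | ethyl 4-methylpent-3-enoate | CCOC(=O)CC=C(C)C | starting material
14 | lithium 1,1-dibromo-5-methylhexa-1,4-dien-2-olate (not isolated) | [Li+].[O-]C(CC=C(C)C)=C(Br)Br | intermediate
15 | lithium 5-methylhex-4-en-1-yn-1-olate (not isolated) | [Li+].[O-]C#CCC=C(C)C | intermediate
16 | triisopropyl[(5-methylhex-4-en-1-yn-1-yl)oxy]silane | CC(C)=CCC#CO[Si](C(C)C)(C(C)C)C(C)C | intermediate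
17 | 5-[4-(tert-butyldimethylsilyloxy)-3-prenylphenyl]-2-(2-oxoethenyl)-4H-pyran-4-one, the pyranonylketene (not isolated) | O=C=Cc1cc(=O)c(-c2ccc(O[Si](C)(C)C(C)(C)C)c(CC=C(C)C)c2)co1 | intermediate
18 | 4-(5-aryl-4-oxo-4H-pyran-2-yl)-2-prenyl-3-(triisopropylsilyloxy)cyclobut-2-en-1-one, racemic (not isolated) | O=C1C(CC=C(C)C)=C(O[Si](C(C)C)(C(C)C)C(C)C)C1c3cc(=O)c(-c2ccc(O[Si](C)(C)C(C)(C)C)c(CC=C(C)C)c2)co3 | intermediate
19 | 4-(5-aryl-4-oxo-4H-pyran-2-yl)-2-prenyl-3-(triisopropylsilyloxy)buta-1,3-dien-1-one, ketene carbon and pyranonyl group cis on the C7=C8 bond (not isolated) | O=C=C(CC=C(C)C)/C(O[Si](C(C)C)(C(C)C)C(C)C)=C\c1cc(=O)c(-c2ccc(O[Si](C)(C)C(C)(C)C)c(CC=C(C)C)c2)co1 | intermediate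
20 | 4aH-chromene-4,5-dione tautomer of 21 (sp3 C4a–H), racemic (not isolated) | O=C1C(CC=C(C)C)=C(O[Si](C(C)C)(C(C)C)C(C)C)C=C2OC=C(c3ccc(O[Si](C)(C)C(C)(C)C)c(CC=C(C)C)c3)C(=O)C12 | intermediate
21 | 5-hydroxy-7-(triisopropylsilyloxy)-4'-(tert-butyldimethylsilyloxy)-6,3'-diprenylisoflavone | CC(C)=CCc1cc(-c2coc3cc(O[Si](C(C)C)(C(C)C)C(C)C)c(CC=C(C)C)c(O)c3c2=O)ccc1O[Si](C)(C)C(C)(C)C | intermediate
22 | 5-(allyloxycarbonyloxy)-7-(triisopropylsilyloxy)-4'-(tert-butyldimethylsilyloxy)-6,3'-diprenylisoflavone | CC(C)=CCc1cc(-c2coc3cc(O[Si](C(C)C)(C(C)C)C(C)C)c(CC=C(C)C)c(OC(=O)OCC=C)c3c2=O)ccc1O[Si](C)(C)C(C)(C)C | intermediate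
23 | lithium 5-(allyloxycarbonyloxy)-3-aryl-6-prenyl-7-(triisopropylsilyloxy)-2H-chromen-4-olate (not isolated) | [Li+].[O-]C1=C(c2ccc(O[Si](C)(C)C(C)(C)C)c(CC=C(C)C)c2)COc2cc(O[Si](C(C)C)(C(C)C)C(C)C)c(CC=C(C)C)c(OC(=O)OCC=C)c12 | intermediate
24 | allyl 5-(allyloxycarbonyloxy)-3-[4-(tert-butyldimethylsilyloxy)-3-prenylphenyl]-6-prenyl-7-(triisopropylsilyloxy)-2H-chromen-4-yl carbonate | C=CCOC(=O)OC1=C(c2ccc(O[Si](C)(C)C(C)(C)C)c(CC=C(C)C)c2)COc2cc(O[Si](C(C)C)(C(C)C)C(C)C)c(CC=C(C)C)c(OC(=O)OCC=C)c12 | intermediate
25 | (3R)-5-hydroxy-7-(triisopropylsilyloxy)-4'-(tert-butyldimethylsilyloxy)-6,3'-diprenylisoflavanone | CC(C)=CCc1cc([C@@H]2COc3cc(O[Si](C(C)C)(C(C)C)C(C)C)c(CC=C(C)C)c(O)c3C2=O)ccc1O[Si](C)(C)C(C)(C)C | intermediate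
26 | (3R)-5,7,4'-trihydroxy-6,3'-diprenylisoflavanone (CNP0206440.1) | CC(C)=CCc1cc([C@@H]2COc3cc(O)c(CC=C(C)C)c(O)c3C2=O)ccc1O | target

**Totals**

Total step count: 13.
Longest linear sequence: 11 steps (1, 2, 3, 5, 6, 7, 9, 10, 11, 12, 13). Steps 4 and 8 are one-step side branches.

**Steps most likely to fail**

**1. Step 9.** Three things may go wrong:
- The ketene may be used up by dimerization or by traces of water before it meets the ynol ether.
- Residual absorption of the aryl-pyranone may divert light into photoisomerization of ring C.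
- The 6π closure onto the acyl-substituted C3 may be slow enough that the cyclobutenone–dienylketene equilibrium drains into oligomerization.

The fallback uses known chemistry only: ring A is bought as a phloroglucinol, and the C6 side chain is placed by a sigmatropic shift instead of by ring construction. It sets out from boronate 5 and comes back at 21.

Commercial 2,4,6-trihydroxyacetophenone is silylated at the hydroxyl para to the acetyl group (TIPSCl, imidazole, DMF) to 1-[2,6-dihydroxy-4-(triisopropylsilyloxy)phenyl]ethanone F1. Mono-allylation under Mitsunobu conditions (allyl alcohol, PPh3, DIAD, THF) gives 1-[2-(allyloxy)-6-hydroxy-4-(triisopropylsilyloxy)phenyl]ethanone F2. Condensation with DMF dimethyl acetal gives (E)-1-[2-(allyloxy)-6-hydroxy-4-(triisopropylsilyloxy)phenyl]-3-(dimethylamino)prop-2-en-1-one F3, and I2 in CHCl3 closes ring C to 5-(allyloxy)-3-iodo-7-(triisopropylsilyloxy)-4H-chromen-4-one F4.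

Suzuki–Miyaura coupling of F4 with 5 (PdCl2(dppf), K3PO4) gives 5-(allyloxy)-7-(triisopropylsilyloxy)-4'-(tert-butyldimethylsilyloxy)-3'-prenylisoflavone F5. Aromatic Claisen rearrangement in N,N-diethylaniline at 190 °C can deliver the allyl group only to C6, because the other ortho position C4a is blocked. It gives 6-allyl-5-hydroxy-7-(triisopropylsilyloxy)-4'-(tert-butyldimethylsilyloxy)-3'-prenylisoflavone F6. Cross metathesis with 2-methylbut-2-ene (second-generation Grubbs catalyst, CH2Cl2, 40 °C) turns the allyl into the prenyl group and gives 21.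

**2. Step 12.** Four things may go wrong:
- Facial selectivity may be poor, because ring B has no ortho substituent and this reaction type works best with hindered α-aryl groups.
- Early release of O5–H may open an achiral proton relay next to the enolate oxygen.
- C-allylation at C3 may compete with protonation.
- C3 may epimerize during chromatography.

The fallback replaces catalyst control by resolution with recycling. It sets out from 24 and comes back at 25. Pd(PPh3)4 and Meldrum's acid in THF remove both allyl carbonates and give racemic 5-hydroxy-7-(triisopropylsilyloxy)-4'-(tert-butyldimethylsilyloxy)-6,3'-diprenylisoflavanone F7.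

Preparative SFC on an amylose tris(3,5-dimethylphenylcarbamate) phase separates 25 from (3S)-5-hydroxy-7-(triisopropylsilyloxy)-4'-(tert-butyldimethylsilyloxy)-6,3'-diprenylisoflavanone F8. The latter is re-equilibrated to F7 with catalytic Et3N in toluene at 40 °C and fed back to the separation.

**3. Step 8.** The lithium bases may deprotonate the doubly activated α-CH2 of the β,γ-unsaturated ester instead of letting LiCHBr2 add. The double bond may also drift into conjugation, so that little ynolate forms.

The fallback makes the ynolate by oxidation of an acetylide instead of by ester homologation. It sets out from prenyl bromide 2 and comes back at ynolate 15. Ethynylmagnesium bromide with catalytic CuCl in THF couples with 2 at the primary carbon to give 5-methylhex-4-en-1-yne F9. One equivalent of n-BuLi at −78 °C gives lithium 5-methylhex-4-en-1-yn-1-ide F10. Lithium tert-butyl peroxide (from t-BuOOH and LiN(SiMe3)2, THF, −78 → 0 °C) transfers oxygen to the acetylide carbon to give 15, which is silylated with TIPSOTf as in step 8.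

**Further compounds**

F1 | step 9 | 1-[2,6-dihydroxy-4-(triisopropylsilyloxy)phenyl]ethanone | CC(=O)c1c(O)cc(O[Si](C(C)C)(C(C)C)C(C)C)cc1O
F2 | step 9 | 1-[2-(allyloxy)-6-hydroxy-4-(triisopropylsilyloxy)phenyl]ethanone | CC(=O)c1c(O)cc(O[Si](C(C)C)(C(C)C)C(C)C)cc1OCC=C
F3 | step 9 | (E)-1-[2-(allyloxy)-6-hydroxy-4-(triisopropylsilyloxy)phenyl]-3-(dimethylamino)prop-2-en-1-one | CN(C)/C=C/C(=O)c1c(O)cc(O[Si](C(C)C)(C(C)C)C(C)C)cc1OCC=C
F4 | step 9 | 5-(allyloxy)-3-iodo-7-(triisopropylsilyloxy)-4H-chromen-4-one | O=c1c(I)coc2cc(O[Si](C(C)C)(C(C)C)C(C)C)cc(OCC=C)c12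
F5 | step 9 | 5-(allyloxy)-7-(triisopropylsilyloxy)-4'-(tert-butyldimethylsilyloxy)-3'-prenylisoflavone | O=c1c(-c3ccc(O[Si](C)(C)C(C)(C)C)c(CC=C(C)C)c3)coc2cc(O[Si](C(C)C)(C(C)C)C(C)C)cc(OCC=C)c12
F6 | step 9 | 6-allyl-5-hydroxy-7-(triisopropylsilyloxy)-4'-(tert-butyldimethylsilyloxy)-3'-prenylisoflavone | O=c1c(-c3ccc(O[Si](C)(C)C(C)(C)C)c(CC=C(C)C)c3)coc2cc(O[Si](C(C)C)(C(C)C)C(C)C)c(CC=C)c(O)c12
F7 | step 12 | racemic 5-hydroxy-7-(triisopropylsilyloxy)-4'-(tert-butyldimethylsilyloxy)-6,3'-diprenylisoflavanone | CC(C)=CCc1cc(C2COc3cc(O[Si](C(C)C)(C(C)C)C(C)C)c(CC=C(C)C)c(O)c3C2=O)ccc1O[Si](C)(C)C(C)(C)C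
F8 | step 12 | (3S)-5-hydroxy-7-(triisopropylsilyloxy)-4'-(tert-butyldimethylsilyloxy)-6,3'-diprenylisoflavanone | CC(C)=CCc1cc([C@H]2COc3cc(O[Si](C(C)C)(C(C)C)C(C)C)c(CC=C(C)C)c(O)c3C2=O)ccc1O[Si](C)(C)C(C)(C)C
F9 | step 8 | 5-methylhex-4-en-1-yne | C#CCC=C(C)C
F10 | step 8 | lithium 5-methylhex-4-en-1-yn-1-ide | [Li]C#CCC=C(C)C
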